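## Retrosynthetic overview

- Target 37 comes from trans-fused diketone 31: the C8 dienyl arm by two olefinations of a C8 aldehyde, the C4 methyl and C4=C5 alkene through the enol triflate of a C4 ketone, and the acid from its methyl ester.
- Feature used: with C4 as a ketone, the C4 and C2 carbonyls are 1,4-related through C3a and C3. Ring B (C3a–C4–C5–C6–C7–C7a) therefore opens at C4–C3a to aldehyde 29, whose C4 acyl-anion equivalent adds to C3a of the 2-methylcyclopent-2-enone (ring A) in a Stetter reaction.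
- Ring A is formed first: an Ireland–Claisen rearrangement makes C1–C7a with chirality transfer from an (S)-allylic butanoate, then ring-closing metathesis makes C3=C3a. Ring B is formed second, by the key step.
- The vicinal quaternary carbons C6 and C7 come from one chelation-controlled dianionic Ireland–Claisen rearrangement (bond C6–C7) of a β-hydroxy ester, made by an auxiliary aldol, onto a stereodefined (E)-trisubstituted allyl unit.

Key step: step 22

Remark: labels C1–C7a follow the hexahydroindene numbering of the target and C8 is the exocyclic carbon on C6. C8 is carried as a diethyl acetal and not as a silyloxymethyl group, because a free C8 hydroxyl would sit cis to the C7 ester and close to a γ-lactone; 29 and 31 therefore bear CH(OEt)2 at C6.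

## Route

Step 1
Reactants: 1 3,3-diethoxyprop-1-yne
Product: 2 4,4-diethoxybut-2-yn-1-ol
Conditions: n-BuLi, THF, −78 °C; (CH2O)n, −78 → 23 °C; H2O
Reagents that add atoms: formaldehyde (as paraformaldehyde), C=O
Why: Deprotonation of the terminal alkyne and addition of the lithium acetylide to formaldehyde (alkynylation of an aldehyde) should give the propargylic alcohol; no stereocentre is formed.

Step 2
Reactants: 2 4,4-diethoxybut-2-yn-1-ol
Product: 4 (Z)-4,4-diethoxy-3-iodobut-2-en-1-ol, via cyclic alkenylalanate 3 (not isolated)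
Conditions: NaAlH2(OCH2CH2OCH3)2 (Red-Al), THF, 0 °C; I2, −78 °C; aq. KNaC4H4O6 (potassium sodium tartrate)
Reagents that add atoms: iodine, II
Why: Hydroxyl-directed trans-hydroalumination with Red-Al places aluminium on C3 inside a five-membered alanate (3), and iodinolysis with retention should give the (Z)-iodoalkene with iodine cis to the hydroxymethyl group.

Step 3
Reactants: 4 (Z)-4,4-diethoxy-3-iodobut-2-en-1-ol
Product: 5 (E)-4,4-diethoxy-3-ethylbut-2-en-1-ol
Conditions: Et2Zn (2.5 equiv), Pd(dppf)Cl2 (5 mol%), THF, 50 °C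
Reagents that add atoms: diethylzinc, CC[Zn]CC
Why: Negishi coupling of the alkenyl iodide with diethylzinc proceeds with retention at the sp2 carbon, so the ethyl group should end up cis to CH2OH, which is the (E)-alkene needed for the chair transition state of step 7.

Step 4
Reactants: 6 (R)-4-benzylthiazolidine-2-thione; 7 butanoyl chloride
Product: 8 (R)-4-benzyl-3-butanoylthiazolidine-2-thione
Conditions: Et3N, 4-(dimethylamino)pyridine (cat.), CH2Cl2, 0 °C
Reagents that add atoms: none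
Why: N-Acylation of the thiazolidinethione with the acid chloride under 4-(dimethylamino)pyridine catalysis is a standard way to load this auxiliary.

Step 5
Reactants: 8 (R)-4-benzyl-3-butanoylthiazolidine-2-thione; 9 (benzyloxy)acetaldehyde
Product: 10 (2R,3R)-1-[(4R)-4-benzyl-2-thioxothiazolidin-3-yl]-4-(benzyloxy)-2-ethyl-3-hydroxybutan-1-one
Conditions: TiCl4, iPr2NEt, N-methylpyrrolidin-2-one, CH2Cl2, 0 °C; then 9, −78 → 0 °C
Reagents that add atoms: none
Why: Titanium-mediated soft enolisation gives the (Z)-enolate, which reacts through a Zimmerman–Traxler chair on the face away from the auxiliary benzyl group (auxiliary-controlled syn aldol addition) and should set the (3R)-carbinol carbon, the only centre of 10 that is carried forward.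

Step 6
Reactants: 10 (2R,3R)-1-[(4R)-4-benzyl-2-thioxothiazolidin-3-yl]-4-(benzyloxy)-2-ethyl-3-hydroxybutan-1-one; 5 (E)-4,4-diethoxy-3-ethylbut-2-en-1-ol
Product: 11 (E)-4,4-diethoxy-3-ethylbut-2-en-1-yl (2R,3R)-4-(benzyloxy)-2-ethyl-3-hydroxybutanoate
Conditions: imidazole, CH2Cl2, 23 °C
Reagents that add atoms: none
Why: The N-acylthiazolidinethione is an activated amide, so imidazole-catalysed acyl transfer to the primary allylic alcohol (transesterification) should give the ester and release the auxiliary without protection of the β-hydroxyl group.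

Step 7
Reactants: 11 (E)-4,4-diethoxy-3-ethylbut-2-en-1-yl (2R,3R)-4-(benzyloxy)-2-ethyl-3-hydroxybutanoate
Product: 12 (2S,3S)-2-[(1R)-2-(benzyloxy)-1-hydroxyethyl]-3-(diethoxymethyl)-2,3-diethylpent-4-enoic acid
Conditions: LiN(iPr)2 (2.3 equiv), THF, −78 → −20 °C; then 23 → 50 °C; aq. HCl to pH 4, 0 °C
Reagents that add atoms: none
Why: In the dianionic Ireland–Claisen rearrangement the lithium alkoxide and the enolate oxygen form a six-membered chelate that fixes the enolate geometry (ethyl cis to the allyloxy group), the allyl terminus adds through a chair transition state to the enolate face anti to the CH2OBn group of the (R)-carbinol, and with the (E)-alkene this should set C7 and C6 (both S here) as the syn-diethyl pair of the target.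

Step 8
Reactants: 12 (2S,3S)-2-[(1R)-2-(benzyloxy)-1-hydroxyethyl]-3-(diethoxymethyl)-2,3-diethylpent-4-enoic acid
Product: 13 methyl (2S,3S)-2-[(1R)-2-(benzyloxy)-1-hydroxyethyl]-3-(diethoxymethyl)-2,3-diethylpent-4-enoate
Conditions: Me3SiCHN2, MeOH/toluene, 0 °C
Reagents that add atoms: (trimethylsilyl)diazomethane, C[Si](C)(C)C=[N+]=[N-]
Why: O-Methylation of the carboxylic acid with (trimethylsilyl)diazomethane occurs at the carboxylate oxygen and should therefore work despite the two flanking quaternary carbons.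

Step 9
Reactants: 13 methyl (2S,3S)-2-[(1R)-2-(benzyloxy)-1-hydroxyethyl]-3-(diethoxymethyl)-2,3-diethylpent-4-enoate
Product: 15 methyl (2S,3S)-2-[(1R)-2-(benzyloxy)-1-hydroxyethyl]-3-(diethoxymethyl)-2,3-diethyl-5-hydroxypentanoate, via B-alkyl-9-BBN adduct 14 (not isolated)
Conditions: 9-BBN (3 equiv), THF, 23 → 50 °C; 30% H2O2, aq. NaOAc, 0 → 23 °C
Reagents that add atoms: hydrogen peroxide, OO
Why: Anti-Markovnikov hydroboration of the only alkene with 9-BBN followed by buffered peroxide oxidation should give the primary alcohol, the acetate buffer keeping the δ-hydroxy ester from closing to a lactone.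

Step 10
Reactants: 15 methyl (2S,3S)-2-[(1R)-2-(benzyloxy)-1-hydroxyethyl]-3-(diethoxymethyl)-2,3-diethyl-5-hydroxypentanoate
Product: 16 methyl (2S,3S)-2-[(1R)-2-(benzyloxy)-1-hydroxyethyl]-5-[(tert-butyldimethylsilyl)oxy]-3-(diethoxymethyl)-2,3-diethylpentanoate
Conditions: TBSCl, imidazole, CH2Cl2, 0 °C
Reagents that add atoms: tert-butyldimethylsilyl chloride, CC(C)(C)[Si](C)(C)Cl
Why: Silylation with TBSCl and imidazole should take place at the primary hydroxyl group only, since the secondary one is neopentyl-like and hindered.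

Step 11
Reactants: 16 methyl (2S,3S)-2-[(1R)-2-(benzyloxy)-1-hydroxyethyl]-5-[(tert-butyldimethylsilyl)oxy]-3-(diethoxymethyl)-2,3-diethylpentanoate
Product: 17 methyl (2S,3S)-5-[(tert-butyldimethylsilyl)oxy]-3-(diethoxymethyl)-2-[(1R)-1,2-dihydroxyethyl]-2,3-diethylpentanoate
Conditions: H2 (1 atm), Pd(OH)2/C, EtOAc, 23 °C
Reagents that add atoms: none
Why: Hydrogenolysis over Pd(OH)2/C should cleave the benzyl ether and leave silyl ether, acetal and ester untouched, no alkene being present any more.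

Step 12
Reactants: 17 methyl (2S,3S)-5-[(tert-butyldimethylsilyl)oxy]-3-(diethoxymethyl)-2-[(1R)-1,2-dihydroxyethyl]-2,3-diethylpentanoate
Product: 18 methyl (2S,3S)-5-[(tert-butyldimethylsilyl)oxy]-3-(diethoxymethyl)-2,3-diethyl-2-formylpentanoate
Conditions: NaIO4, THF/pH 7 buffer, 23 °C
Reagents that add atoms: none
Why: Periodate glycol cleavage removes the terminal CH2OH carbon and turns the former carbinol carbon into the C7a aldehyde; C7 is quaternary and cannot epimerise.

Step 13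
Reactants: 18 methyl (2S,3S)-5-[(tert-butyldimethylsilyl)oxy]-3-(diethoxymethyl)-2,3-diethyl-2-formylpentanoate
Product: 19 methyl (2R,3S)-5-[(tert-butyldimethylsilyl)oxy]-3-(diethoxymethyl)-2,3-diethyl-2-[(1E)-3-oxobut-1-en-1-yl]pentanoate
Conditions: (MeO)2P(O)CH2C(O)CH3, LiCl, iPr2NEt, MeCN, 23 → 40 °C
Reagents that add atoms: dimethyl (2-oxopropyl)phosphonate, COP(=O)(OC)CC(C)=O
Why: Horner–Wadsworth–Emmons olefination with the ketophosphonate under mild LiCl/amine conditions should give the (E)-enone and avoids hydroxide, which could deformylate the α-formyl ester.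

Step 14
Reactants: 19 methyl (2R,3S)-5-[(tert-butyldimethylsilyl)oxy]-3-(diethoxymethyl)-2,3-diethyl-2-[(1E)-3-oxobut-1-en-1-yl]pentanoate
Product: 20 methyl (2R,3S)-5-[(tert-butyldimethylsilyl)oxy]-3-(diethoxymethyl)-2,3-diethyl-2-[(1E,3S)-3-hydroxybut-1-en-1-yl]pentanoate
Conditions: (R)-1-methyl-3,3-diphenyltetrahydro-1H,3H-pyrrolo[1,2-c][1,3,2]oxazaborole (0.5 equiv), catecholborane, toluene, −78 °C
Reagents that add atoms: none
Why: Corey–Bakshi–Shibata reduction with the (R)-oxazaborolidine treats the alkenyl group as the large substituent and should deliver hydride to the face that gives the (S)-allylic alcohol, under reagent control far from the C6/C7 centres.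

Step 15
Reactants: 20 methyl (2R,3S)-5-[(tert-butyldimethylsilyl)oxy]-3-(diethoxymethyl)-2,3-diethyl-2-[(1E,3S)-3-hydroxybut-1-en-1-yl]pentanoate
Product: 21 methyl (2R,3S)-2-[(1E,3S)-3-(butanoyloxy)but-1-en-1-yl]-5-[(tert-butyldimethylsilyl)oxy]-3-(diethoxymethyl)-2,3-diethylpentanoate
Conditions: (CH3CH2CH2CO)2O, Et3N, 4-(dimethylamino)pyridine (cat.), CH2Cl2, 0 → 23 °C
Reagents that add atoms: butanoic anhydride, CCCC(=O)OC(=O)CCC
Why: Acylation of the secondary allylic alcohol with butanoic anhydride under 4-(dimethylamino)pyridine catalysis should give the ester needed for the rearrangement.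

Step 16
Reactants: 21 methyl (2R,3S)-2-[(1E,3S)-3-(butanoyloxy)but-1-en-1-yl]-5-[(tert-butyldimethylsilyl)oxy]-3-(diethoxymethyl)-2,3-diethylpentanoate
Product: 24 (2S,3R,4R,5S)-7-[(tert-butyldimethylsilyl)oxy]-5-(diethoxymethyl)-2,4,5-triethyl-4-(methoxycarbonyl)-3-[(1E)-prop-1-en-1-yl]heptanoic acid, via (Z)-silyl ketene acetal 22 (not isolated), via trimethylsilyl ester 23 (not isolated)
Conditions: LiN(iPr)2, THF/DMPU (3:1), −78 °C; Me3SiCl/Et3N; −78 → 60 °C; aq. citric acid
Reagents that add atoms: none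
Why: Ireland–Claisen rearrangement: deprotonation in THF/DMPU should give the enolate with ethyl trans to the allyloxy group, trapped as the (Z)-silyl ketene acetal 22, and the chair transition state with the carbinol methyl group equatorial transfers the (S)-carbinol configuration to C7a (R) while the enolate geometry sets C1 (S), giving the new (E)-propenyl group.

Step 17
Reactants: 24 (2S,3R,4R,5S)-7-[(tert-butyldimethylsilyl)oxy]-5-(diethoxymethyl)-2,4,5-triethyl-4-(methoxycarbonyl)-3-[(1E)-prop-1-en-1-yl]heptanoic acid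
Product: 25 (2S,3R,4R,5S)-7-[(tert-butyldimethylsilyl)oxy]-5-(diethoxymethyl)-2,4,5-triethyl-N-methoxy-4-(methoxycarbonyl)-N-methyl-3-[(1E)-prop-1-en-1-yl]heptanamide
Conditions: MeNHOMe·HCl, N-(3-dimethylaminopropyl)-N′-ethylcarbodiimide hydrochloride, 1-hydroxybenzotriazole (cat.), iPr2NEt, CH2Cl2, 0 → 23 °C
Reagents that add atoms: N,O-dimethylhydroxylamine hydrochloride, CNOC.Cl
Why: Carbodiimide-mediated amide coupling should convert the acid into the N-methoxy-N-methyl (Weinreb) amide.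

Step 18
Reactants: 25 (2S,3R,4R,5S)-7-[(tert-butyldimethylsilyl)oxy]-5-(diethoxymethyl)-2,4,5-triethyl-N-methoxy-4-(methoxycarbonyl)-N-methyl-3-[(1E)-prop-1-en-1-yl]heptanamide
Product: 26 methyl (2R,3S)-5-[(tert-butyldimethylsilyl)oxy]-3-(diethoxymethyl)-2,3-diethyl-2-[(2E,4R,5S)-5-ethyl-7-methyl-6-oxoocta-2,7-dien-4-yl]pentanoate
Conditions: CH2=C(CH3)MgBr (3 equiv), THF, 0 → 23 °C
Reagents that add atoms: isopropenylmagnesium bromide, CC(=C)[Mg]Br
Why: Weinreb ketone synthesis: the Grignard reagent adds once to give a stable magnesium chelate, which should release the isopropenyl ketone on work-up, while the methyl ester between two quaternary carbons is too hindered to react.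

Step 19
Reactants: 26 methyl (2R,3S)-5-[(tert-butyldimethylsilyl)oxy]-3-(diethoxymethyl)-2,3-diethyl-2-[(2E,4R,5S)-5-ethyl-7-methyl-6-oxoocta-2,7-dien-4-yl]pentanoate
Product: 27 methyl (2R,3S)-5-[(tert-butyldimethylsilyl)oxy]-3-(diethoxymethyl)-2,3-diethyl-2-[(1R,5S)-5-ethyl-3-methyl-4-oxocyclopent-2-en-1-yl]pentanoate
Conditions: second-generation Hoveyda–Grubbs catalyst RuCl2(H2IMes)(=CH-C6H4-2-OiPr) (10 mol%), toluene, 80 °C
Reagents that add atoms: none
Why: Ring-closing metathesis of the isopropenyl ketone with the propenyl group should form the C3=C3a bond of the 2-methylcyclopent-2-enone (ring A) with loss of propene, no other alkene being left in the molecule.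

Step 20
Reactants: 27 methyl (2R,3S)-5-[(tert-butyldimethylsilyl)oxy]-3-(diethoxymethyl)-2,3-diethyl-2-[(1R,5S)-5-ethyl-3-methyl-4-oxocyclopent-2-en-1-yl]pentanoate
Product: 28 methyl (2R,3S)-3-(diethoxymethyl)-2,3-diethyl-2-[(1R,5S)-5-ethyl-3-methyl-4-oxocyclopent-2-en-1-yl]-5-hydroxypentanoate
Conditions: HF·pyridine, pyridine, THF, 0 °C
Reagents that add atoms: none
Why: Buffered HF·pyridine should cleave the primary TBS ether without touching the acetal, and avoids the alkoxide that fluoride salts would generate next to the ester.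

Step 21
Reactants: 28 methyl (2R,3S)-3-(diethoxymethyl)-2,3-diethyl-2-[(1R,5S)-5-ethyl-3-methyl-4-oxocyclopent-2-en-1-yl]-5-hydroxypentanoate
Product: 29 methyl (2R,3S)-3-(diethoxymethyl)-2,3-diethyl-2-[(1R,5S)-5-ethyl-3-methyl-4-oxocyclopent-2-en-1-yl]-5-oxopentanoate
Conditions: Dess–Martin periodinane, NaHCO3, CH2Cl2, 0 → 23 °C
Reagents that add atoms: none
Why: Dess–Martin oxidation of the primary alcohol under bicarbonate buffer should give the aldehyde without epimerising C1 or C7a.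

Step 22
Reactants: 29 methyl (2R,3S)-3-(diethoxymethyl)-2,3-diethyl-2-[(1R,5S)-5-ethyl-3-methyl-4-oxocyclopent-2-en-1-yl]-5-oxopentanoate
Product: 31 methyl (1S,3S,3aR,6S,7R,7aS)-6-(diethoxymethyl)-1,6,7-triethyl-3-methyl-2,4-dioxooctahydro-1H-indene-7-carboxylate, via cis-fused diketone 30 (not isolated)
Conditions: 2-(pentafluorophenyl)-6,7-dihydro-5H-pyrrolo[2,1-c][1,2,4]triazol-2-ium tetrafluoroborate (20 mol%), iPr2NEt (1 equiv), toluene, 60 °C; then DBU (1 equiv), 23 °C
Reagents that add atoms: none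
Why: The free carbene from the triazolium salt adds to the C4 aldehyde of 29 and, after proton transfer, the Breslow intermediate (an acyl-anion equivalent) attacks C3a of the 2-methylcyclopent-2-enone in a conjugate addition, the C2 enolate is protonated at C3 and the carbene is expelled, so that the C4–C3a bond forms and ring B closes. The closest known reaction type is the carbene-catalysed intramolecular Stetter reaction of aliphatic aldehydes with enones that closes six-membered rings, including α-substituted acceptors. Ring B closes in the 6-exo-trig mode (C3a inside the new ring, C3 outside), and the two quaternary carbons C6 and C7 in the tether bias the chain toward the folded conformer. C3a forms first cis to the C7a–C7 bond (30) because the tether can only reach the enone face it is attached to; DBU then epimerises C3a through the C4 enolate to the trans fusion of 31, the only isomer in which neither C3 nor C1 is syn-axial to the C7 or C6 ethyl group, and C3 settles by reversible enolisation of the C2 ketone with its methyl group trans to C4. The step needs acyl-anion addition to outrun enolisation of the aldehyde (5-exo Michael closure from C5 or aldol onto C2) and γ-deprotonation at C7a; the electron-poor N-pentafluorophenyl triazolium with a weak amine base, the neopentyl position of C5 and the hindered C7a–H should secure this.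

Step 23
Reactants: 31 methyl (1S,3S,3aR,6S,7R,7aS)-6-(diethoxymethyl)-1,6,7-triethyl-3-methyl-2,4-dioxooctahydro-1H-indene-7-carboxylate
Product: 32 methyl (1S,3S,3aR,6S,7R,7aR)-6-(diethoxymethyl)-1,6,7-triethyl-3-methyl-2-oxo-4-{[(trifluoromethyl)sulfonyl]oxy}-2,3,3a,6,7,7a-hexahydro-1H-indene-7-carboxylate
Conditions: KN(SiMe3)2 (1.05 equiv), THF, −78 °C; PhNTf2; aq. NH4Cl
Reagents that add atoms: N-phenylbis(trifluoromethanesulfonimide), O=S(=O)(N(c1ccccc1)S(=O)(=O)C(F)(F)F)C(F)(F)F
Why: Kinetic deprotonation with KN(SiMe3)2 at −78 °C should take place at C5, the only α-methylene (the C2 ketone and C3a offer only hindered methines), and O-triflation of the C4 enolate with PhNTf2 fixes the C4=C5 double bond (enol triflate formation).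

Step 24
Reactants: 32 methyl (1S,3S,3aR,6S,7R,7aR)-6-(diethoxymethyl)-1,6,7-triethyl-3-methyl-2-oxo-4-{[(trifluoromethyl)sulfonyl]oxy}-2,3,3a,6,7,7a-hexahydro-1H-indene-7-carboxylate
Product: 33 methyl (1S,3S,3aR,6S,7R,7aR)-6-(diethoxymethyl)-1,6,7-triethyl-3,4-dimethyl-2-oxo-2,3,3a,6,7,7a-hexahydro-1H-indene-7-carboxylate
Conditions: Me2Zn, Pd(PPh3)4 (5 mol%), THF, 0 → 40 °C
Reagents that add atoms: dimethylzinc, C[Zn]C
Why: Negishi coupling of the alkenyl triflate with dimethylzinc should install the C4 methyl group with retention of the C4=C5 position and is compatible with the ketone and the ester.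

Step 25
Reactants: 33 methyl (1S,3S,3aR,6S,7R,7aR)-6-(diethoxymethyl)-1,6,7-triethyl-3,4-dimethyl-2-oxo-2,3,3a,6,7,7a-hexahydro-1H-indene-7-carboxylate
Product: 34 methyl (1S,3S,3aR,6S,7R,7aR)-1,6,7-triethyl-6-formyl-3,4-dimethyl-2-oxo-2,3,3a,6,7,7a-hexahydro-1H-indene-7-carboxylate
Conditions: p-toluenesulfonic acid monohydrate (cat.), acetone/H2O, 40 °C
Reagents that add atoms: water, O
Why: Acid-catalysed acetal hydrolysis should free the C8 aldehyde, which has no α-hydrogen and therefore can neither epimerise nor move into conjugation.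

Step 26
Reactants: 34 methyl (1S,3S,3aR,6S,7R,7aR)-1,6,7-triethyl-6-formyl-3,4-dimethyl-2-oxo-2,3,3a,6,7,7a-hexahydro-1H-indene-7-carboxylate
Product: 35 methyl (1S,3S,3aR,6R,7R,7aR)-1,6,7-triethyl-6-[(1E)-2-formylbut-1-en-1-yl]-3,4-dimethyl-2-oxo-2,3,3a,6,7,7a-hexahydro-1H-indene-7-carboxylate
Conditions: Ph3P=C(Et)CHO, toluene, 110 °C
Reagents that add atoms: 2-(triphenylphosphoranylidene)butanal, CCC(C=O)=P(c1ccccc1)(c1ccccc1)c1ccccc1
Why: Wittig reaction with the stabilised formyl ylide should give the (E)-trisubstituted enal (formyl group trans to C6) and is selective for the aldehyde over the C2 ketone.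

Step 27
Reactants: 35 methyl (1S,3S,3aR,6R,7R,7aR)-1,6,7-triethyl-6-[(1E)-2-formylbut-1-en-1-yl]-3,4-dimethyl-2-oxo-2,3,3a,6,7,7a-hexahydro-1H-indene-7-carboxylate
Product: 36 methyl (1S,3S,3aR,6R,7R,7aR)-1,6,7-triethyl-6-[(1E,3E)-2-ethyl-4-phenylbuta-1,3-dien-1-yl]-3,4-dimethyl-2-oxo-2,3,3a,6,7,7a-hexahydro-1H-indene-7-carboxylate
Conditions: (EtO)2P(O)CH2Ph, NaN(SiMe3)2, THF, −78 → 0 °C
Reagents that add atoms: diethyl benzylphosphonate, CCOP(=O)(Cc1ccccc1)OCC
Why: Horner–Wadsworth–Emmons olefination of the enal with the benzylphosphonate anion should give the (E)-styryl alkene and so the (1E,3E)-diene.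

Step 28
Reactants: 36 methyl (1S,3S,3aR,6R,7R,7aR)-1,6,7-triethyl-6-[(1E,3E)-2-ethyl-4-phenylbuta-1,3-dien-1-yl]-3,4-dimethyl-2-oxo-2,3,3a,6,7,7a-hexahydro-1H-indene-7-carboxylate
Product: 37 (1S,3S,3aR,6R,7R,7aR)-1,6,7-triethyl-6-[(1E,3E)-2-ethyl-4-phenylbuta-1,3-dien-1-yl]-3,4-dimethyl-2-oxo-2,3,3a,6,7,7a-hexahydro-1H-indene-7-carboxylic acid
Conditions: NaSEt, DMF, 90 °C; aq. HCl
Reagents that add atoms: none
Why: The ester carbonyl is shielded by two quaternary carbons, so the ester is cleaved by SN2 attack of ethanethiolate on the methyl group (nucleophilic dealkylation), which leaves all stereocentres untouched.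

## Compound list

1 | 3,3-diethoxyprop-1-yne | C#CC(OCC)OCC | starting material
2 | 4,4-diethoxybut-2-yn-1-ol | OCC#CC(OCC)OCC | intermediate
3 | sodium 3-(diethoxymethyl)-2,2-bis(2-methoxyethoxy)-2,5-dihydro-1,2-oxaluminol-2-uide (cyclic alkenylalanate; not isolated) | [Na+].CCOC(OCC)C1=CCO[Al-]1(OCCOC)OCCOC | intermediate
4 | (Z)-4,4-diethoxy-3-iodobut-2-en-1-ol | OC/C=C(\I)C(OCC)OCC | intermediate
5 | (E)-4,4-diethoxy-3-ethylbut-2-en-1-ol | OC/C=C(\CC)C(OCC)OCC | intermediate
6 | (R)-4-benzylthiazolidine-2-thione | S=C1N[C@H](Cc2ccccc2)CS1 | starting material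
7 | butanoyl chloride | CCCC(=O)Cl | starting material
8 | (R)-4-benzyl-3-butanoylthiazolidine-2-thione | CCCC(=O)N1[C@H](Cc2ccccc2)CSC1=S | intermediate
9 | (benzyloxy)acetaldehyde | O=CCOCc1ccccc1 | starting material
10 | (2R,3R)-1-[(4R)-4-benzyl-2-thioxothiazolidin-3-yl]-4-(benzyloxy)-2-ethyl-3-hydroxybutan-1-one | CC[C@@H](C(=O)N1[C@H](Cc2ccccc2)CSC1=S)[C@@H](O)COCc1ccccc1 | intermediate
11 | (E)-4,4-diethoxy-3-ethylbut-2-en-1-yl (2R,3R)-4-(benzyloxy)-2-ethyl-3-hydroxybutanoate | CC[C@@H](C(=O)OC/C=C(\CC)C(OCC)OCC)[C@@H](O)COCc1ccccc1 | intermediate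
12 | (2S,3S)-2-[(1R)-2-(benzyloxy)-1-hydroxyethyl]-3-(diethoxymethyl)-2,3-diethylpent-4-enoic acid | C=C[C@](CC)(C(OCC)OCC)[C@](CC)(C(=O)O)[C@@H](O)COCc1ccccc1 | intermediate
13 | methyl (2S,3S)-2-[(1R)-2-(benzyloxy)-1-hydroxyethyl]-3-(diethoxymethyl)-2,3-diethylpent-4-enoate | C=C[C@](CC)(C(OCC)OCC)[C@](CC)(C(=O)OC)[C@@H](O)COCc1ccccc1 | intermediate
14 | B-alkyl-9-BBN adduct of 13 (boron on C4; not isolated) | B1(C2CCCC1CCC2)CC[C@](CC)(C(OCC)OCC)[C@](CC)(C(=O)OC)[C@@H](O)COCc1ccccc1 | intermediate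
15 | methyl (2S,3S)-2-[(1R)-2-(benzyloxy)-1-hydroxyethyl]-3-(diethoxymethyl)-2,3-diethyl-5-hydroxypentanoate | OCC[C@](CC)(C(OCC)OCC)[C@](CC)(C(=O)OC)[C@@H](O)COCc1ccccc1 | intermediate
16 | methyl (2S,3S)-2-[(1R)-2-(benzyloxy)-1-hydroxyethyl]-5-[(tert-butyldimethylsilyl)oxy]-3-(diethoxymethyl)-2,3-diethylpentanoate | CC(C)(C)[Si](C)(C)OCC[C@](CC)(C(OCC)OCC)[C@](CC)(C(=O)OC)[C@@H](O)COCc1ccccc1 | intermediate
17 | methyl (2S,3S)-5-[(tert-butyldimethylsilyl)oxy]-3-(diethoxymethyl)-2-[(1R)-1,2-dihydroxyethyl]-2,3-diethylpentanoate | CC(C)(C)[Si](C)(C)OCC[C@](CC)(C(OCC)OCC)[C@](CC)(C(=O)OC)[C@@H](O)CO | intermediate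
18 | methyl (2S,3S)-5-[(tert-butyldimethylsilyl)oxy]-3-(diethoxymethyl)-2,3-diethyl-2-formylpentanoate | CC(C)(C)[Si](C)(C)OCC[C@](CC)(C(OCC)OCC)[C@](CC)(C(=O)OC)C=O | intermediate
19 | methyl (2R,3S)-5-[(tert-butyldimethylsilyl)oxy]-3-(diethoxymethyl)-2,3-diethyl-2-[(1E)-3-oxobut-1-en-1-yl]pentanoate | CC(C)(C)[Si](C)(C)OCC[C@](CC)(C(OCC)OCC)[C@](CC)(C(=O)OC)/C=C/C(C)=O | intermediate
20 | methyl (2R,3S)-5-[(tert-butyldimethylsilyl)oxy]-3-(diethoxymethyl)-2,3-diethyl-2-[(1E,3S)-3-hydroxybut-1-en-1-yl]pentanoate | CC(C)(C)[Si](C)(C)OCC[C@](CC)(C(OCC)OCC)[C@](CC)(C(=O)OC)/C=C/[C@H](C)O | intermediate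
21 | methyl (2R,3S)-2-[(1E,3S)-3-(butanoyloxy)but-1-en-1-yl]-5-[(tert-butyldimethylsilyl)oxy]-3-(diethoxymethyl)-2,3-diethylpentanoate | CC(C)(C)[Si](C)(C)OCC[C@](CC)(C(OCC)OCC)[C@](CC)(C(=O)OC)/C=C/[C@H](C)OC(=O)CCC | intermediate
22 | (Z)-O-trimethylsilyl ketene acetal of 21 (ethyl cis to OSiMe3; not isolated) | CC(C)(C)[Si](C)(C)OCC[C@](CC)(C(OCC)OCC)[C@](CC)(C(=O)OC)/C=C/[C@H](C)O/C(=C/CC)O[Si](C)(C)C | intermediate
23 | trimethylsilyl ester of 24 (not isolated) | C[Si](C)(C)OC(=O)[C@@H](CC)[C@@H](/C=C/C)[C@@](CC)(C(=O)OC)[C@@](CC)(C(OCC)OCC)CCO[Si](C)(C)C(C)(C)C | intermediate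
24 | (2S,3R,4R,5S)-7-[(tert-butyldimethylsilyl)oxy]-5-(diethoxymethyl)-2,4,5-triethyl-4-(methoxycarbonyl)-3-[(1E)-prop-1-en-1-yl]heptanoic acid | OC(=O)[C@@H](CC)[C@@H](/C=C/C)[C@@](CC)(C(=O)OC)[C@@](CC)(C(OCC)OCC)CCO[Si](C)(C)C(C)(C)C | intermediate
25 | (2S,3R,4R,5S)-7-[(tert-butyldimethylsilyl)oxy]-5-(diethoxymethyl)-2,4,5-triethyl-N-methoxy-4-(methoxycarbonyl)-N-methyl-3-[(1E)-prop-1-en-1-yl]heptanamide | CON(C)C(=O)[C@@H](CC)[C@@H](/C=C/C)[C@@](CC)(C(=O)OC)[C@@](CC)(C(OCC)OCC)CCO[Si](C)(C)C(C)(C)C | intermediate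
26 | methyl (2R,3S)-5-[(tert-butyldimethylsilyl)oxy]-3-(diethoxymethyl)-2,3-diethyl-2-[(2E,4R,5S)-5-ethyl-7-methyl-6-oxoocta-2,7-dien-4-yl]pentanoate | CC(=C)C(=O)[C@@H](CC)[C@@H](/C=C/C)[C@@](CC)(C(=O)OC)[C@@](CC)(C(OCC)OCC)CCO[Si](C)(C)C(C)(C)C | intermediate
27 | methyl (2R,3S)-5-[(tert-butyldimethylsilyl)oxy]-3-(diethoxymethyl)-2,3-diethyl-2-[(1R,5S)-5-ethyl-3-methyl-4-oxocyclopent-2-en-1-yl]pentanoate | CC(C)(C)[Si](C)(C)OCC[C@](CC)(C(OCC)OCC)[C@](CC)(C(=O)OC)[C@@H]1C=C(C)C(=O)[C@H]1CC | intermediate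
28 | methyl (2R,3S)-3-(diethoxymethyl)-2,3-diethyl-2-[(1R,5S)-5-ethyl-3-methyl-4-oxocyclopent-2-en-1-yl]-5-hydroxypentanoate | OCC[C@](CC)(C(OCC)OCC)[C@](CC)(C(=O)OC)[C@@H]1C=C(C)C(=O)[C@H]1CC | intermediate
29 | methyl (2R,3S)-3-(diethoxymethyl)-2,3-diethyl-2-[(1R,5S)-5-ethyl-3-methyl-4-oxocyclopent-2-en-1-yl]-5-oxopentanoate (key-step precursor) | O=CC[C@](CC)(C(OCC)OCC)[C@](CC)(C(=O)OC)[C@@H]1C=C(C)C(=O)[C@H]1CC | intermediate
30 | methyl (1S,3aS,6S,7R,7aS)-6-(diethoxymethyl)-1,6,7-triethyl-3-methyl-2,4-dioxooctahydro-1H-indene-7-carboxylate (cis-fused; C3 not yet defined; not isolated) | CCOC(OCC)[C@@]1(CC)CC(=O)[C@H]2[C@H]([C@H](CC)C(=O)C2C)[C@@]1(CC)C(=O)OC | intermediate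
31 | methyl (1S,3S,3aR,6S,7R,7aS)-6-(diethoxymethyl)-1,6,7-triethyl-3-methyl-2,4-dioxooctahydro-1H-indene-7-carboxylate (key-step product) | CCOC(OCC)[C@@]1(CC)CC(=O)[C@@H]2[C@H]([C@H](CC)C(=O)[C@H]2C)[C@@]1(CC)C(=O)OC | intermediate
32 | methyl (1S,3S,3aR,6S,7R,7aR)-6-(diethoxymethyl)-1,6,7-triethyl-3-methyl-2-oxo-4-{[(trifluoromethyl)sulfonyl]oxy}-2,3,3a,6,7,7a-hexahydro-1H-indene-7-carboxylate | CCOC(OCC)[C@@]1(CC)C=C(OS(=O)(=O)C(F)(F)F)[C@@H]2[C@H]([C@H](CC)C(=O)[C@H]2C)[C@@]1(CC)C(=O)OC | intermediate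
33 | methyl (1S,3S,3aR,6S,7R,7aR)-6-(diethoxymethyl)-1,6,7-triethyl-3,4-dimethyl-2-oxo-2,3,3a,6,7,7a-hexahydro-1H-indene-7-carboxylate | CCOC(OCC)[C@@]1(CC)C=C(C)[C@@H]2[C@H]([C@H](CC)C(=O)[C@H]2C)[C@@]1(CC)C(=O)OC | intermediate
34 | methyl (1S,3S,3aR,6S,7R,7aR)-1,6,7-triethyl-6-formyl-3,4-dimethyl-2-oxo-2,3,3a,6,7,7a-hexahydro-1H-indene-7-carboxylate | O=C[C@@]1(CC)C=C(C)[C@@H]2[C@H]([C@H](CC)C(=O)[C@H]2C)[C@@]1(CC)C(=O)OC | intermediate
35 | methyl (1S,3S,3aR,6R,7R,7aR)-1,6,7-triethyl-6-[(1E)-2-formylbut-1-en-1-yl]-3,4-dimethyl-2-oxo-2,3,3a,6,7,7a-hexahydro-1H-indene-7-carboxylate | CCC(/C=O)=C\[C@@]1(CC)C=C(C)[C@@H]2[C@H]([C@H](CC)C(=O)[C@H]2C)[C@@]1(CC)C(=O)OC | intermediate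
36 | methyl (1S,3S,3aR,6R,7R,7aR)-1,6,7-triethyl-6-[(1E,3E)-2-ethyl-4-phenylbuta-1,3-dien-1-yl]-3,4-dimethyl-2-oxo-2,3,3a,6,7,7a-hexahydro-1H-indene-7-carboxylate | CCC(/C=C/c1ccccc1)=C\[C@@]1(CC)C=C(C)[C@@H]2[C@H]([C@H](CC)C(=O)[C@H]2C)[C@@]1(CC)C(=O)OC | intermediate
37 | (1S,3S,3aR,6R,7R,7aR)-1,6,7-triethyl-6-[(1E,3E)-2-ethyl-4-phenylbuta-1,3-dien-1-yl]-3,4-dimethyl-2-oxo-2,3,3a,6,7,7a-hexahydro-1H-indene-7-carboxylic acid (CNP0134269.1) | CCC(/C=C/c1ccccc1)=C\[C@@]1(CC)C=C(C)[C@@H]2[C@H]([C@H](CC)C(=O)[C@H]2C)[C@@]1(CC)C(=O)O | target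

## Step count and risk

Total: 28 steps. Longest linear sequence: 26 steps (steps 1–3 and 6–28).

Steps most likely to fail:

1. Step 22 (key step). The Breslow intermediate may add too slowly to the α-methyl-substituted, γ-branched enone, so that enolisation of the aldehyde (5-exo Michael closure from C5, or aldol onto C2) or carbene-mediated self-condensation overtakes the Stetter pathway. Fallback: from 29, samarium diiodide (SmI2, THF/t-BuOH, −78 °C) generates the C4 ketyl, which adds 6-exo to C3a of the enone (reductive aldehyde–enone cyclisation) and should give the cis-fused hydroxy ketone F1. Dess–Martin oxidation of F1 gives the cis-diketone 30, and DBU epimerises it to 31, where the route is rejoined.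

2. Step 7. The hindered lithium dianion may rearrange slowly and instead fragment by loss of the allylic alkoxide (ketene formation) or be recovered unchanged. Fallback: from 11, the hydroxyl group is silylated (Et3SiOTf, 2,6-lutidine) to the triethylsilyl ether F2. The ester is enolised with the enantiomer of a Koga-type chiral lithium amide (lithium N-(2,2,2-trifluoroethyl)-1-phenyl-2-(piperidin-1-yl)ethanamide) that matches the (2R) α-centre, which fixes the enolate geometry without the chelate. Trapping with Me3SiCl and rearrangement as a neutral Ireland–Claisen silyl ketene acetal should give the triethylsilyl-protected acid F3, and HF·pyridine removes the silyl group to return 12. The facial preference then rests on allylic strain and would have to be checked.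

3. Step 23. Deprotonation may compete at C1 or C3 of the C2 ketone or at C3a, giving regioisomeric enol triflates and epimerised material. Fallback: from 31, MeMgBr/CeCl3 (THF, −78 °C) adds to the less hindered six-ring C4 ketone to give the tertiary alcohol F4. Burgess reagent then dehydrates F4 by syn elimination toward C5 (the axial C3a–H is anti to the axial hydroxyl group and cannot take part), which gives 33.

## Further compounds

F1 | step 22 | C4 alcohol corresponding to 30: methyl 6-(diethoxymethyl)-1,6,7-triethyl-4-hydroxy-3-methyl-2-oxooctahydro-1H-indene-7-carboxylate, cis-fused, C3 and C4 as epimer mixtures | CCOC(OCC)[C@@]1(CC)CC(O)[C@H]2[C@H]([C@H](CC)C(=O)C2C)[C@@]1(CC)C(=O)OC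
F2 | step 7 | (E)-4,4-diethoxy-3-ethylbut-2-en-1-yl (2R,3R)-4-(benzyloxy)-2-ethyl-3-[(triethylsilyl)oxy]butanoate | CC[C@@H](C(=O)OC/C=C(\CC)C(OCC)OCC)[C@@H](O[Si](CC)(CC)CC)COCc1ccccc1
F3 | step 7 | O-triethylsilyl ether of acid 12 | C=C[C@](CC)(C(OCC)OCC)[C@](CC)(C(=O)O)[C@@H](O[Si](CC)(CC)CC)COCc1ccccc1
F4 | step 23 | C4 tertiary alcohol from 31: methyl 6-(diethoxymethyl)-1,6,7-triethyl-4-hydroxy-3,4-dimethyl-2-oxooctahydro-1H-indene-7-carboxylate, other centres as in 31, hydroxyl axial | CCOC(OCC)[C@@]1(CC)CC(C)(O)[C@@H]2[C@H]([C@H](CC)C(=O)[C@H]2C)[C@@]1(CC)C(=O)OC
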